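**Retrosynthetic overview**

1. The target is reached from silyl-protected tricycle 32 by desilylation, acetylation at O15, acylation at O8 and a last desilylation.
2. 32 comes from aldehyde–allyl bromide 29 by a Cr(II) Barbier allylation with lactonisation. It rests on the C6–C7 bond, which is common to oxepane B (O, C5, C6, C7, C8, C9, C10) and to the trans-fused α-methylene-γ-butyrolactone (C6, C7, C11, C12, O). The C5 and C10 arms lie on opposite faces of oxepane A (trans-bridged 11-oxabicyclo[4.4.1]undecane).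
3. 29 comes from oxepane 22 by ozonolysis of the C8 vinyl carbinol, Baylis–Hillman reaction, oxidation of C6 and SN2′ bromination.
4. Oxepane A (22) comes from 7-exo opening of a C5–C6 epoxide by the C10 tertiary hydroxyl of (R)-linalool. C3/C4 come from an Evans crotonate aldol, C5 from a hydroxyl-directed epoxidation, C8 from a catalytic vinylzinc addition.
5. Ring order: oxepane A (step 12), then oxepane B and the lactone together (step 17).

Key step: step 17

Remark: atoms carry germacrane numbers (C1–C15). C15 is taken through the key step as its TBS ether, not as the acetate, because an ester 1,3 to the C5–C6 epoxide would compete as a neighbouring group in the oxepane closure; the acetate is put on afterwards.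

**Route**

Step 1
Reactants: 1 (R)-linalool
Product: 3 (R)-3,7-dimethyloct-6-ene-1,3-diol, via B-alkyl-9-BBN adduct 2 (not isolated)
Conditions: 9-BBN (2.2 equiv), THF, 0 → 23 °C; then NaOH, H2O2, 0 °C
Reagents that add atoms: hydrogen peroxide, OO
Why: Brown hydroboration–oxidation; 9-BBN should take the monosubstituted vinyl group anti-Markovnikov and leave the trisubstituted alkene, with C10 untouched.

Step 2
Reactants: 3 (R)-3,7-dimethyloct-6-ene-1,3-diol
Product: 4 (R)-3,7-dimethyl-1,3-bis(trimethylsilyloxy)oct-6-ene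
Conditions: TMSCl, imidazole, DMF, 0 → 23 °C
Reagents that add atoms: chlorotrimethylsilane, C[Si](C)(C)Cl
Why: Silylation of both hydroxyls; the tertiary TMS ether masks O10 so that the later C3 aldehyde cannot close to a lactol, and the primary one is the handle for step 3.

Step 3
Reactants: 4 bis-TMS ether
Product: 6 (R)-3,7-dimethyl-3-(trimethylsilyloxy)oct-6-enal, via alkoxysulfonium chloride 5 (not isolated)
Conditions: (COCl)2, DMSO, CH2Cl2, −78 → −30 °C; then Et3N, −78 → 0 °C
Reagents that add atoms: none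
Why: Swern oxidation applied directly to a primary trimethylsilyl ether, which is exchanged into the alkoxysulfonium salt while the tertiary silyl ether is inert.

Step 4
Reactants: 6 β-silyloxy aldehyde
Product: 7 (3R,5R)-5,9-dimethyl-5-(trimethylsilyloxy)deca-1,8-dien-3-ol
Conditions: salt-free divinylzinc (from vinylMgBr and ZnCl2), (−)-MIB (10 mol%), toluene, −20 → 0 °C; aq NH4Cl
Reagents that add atoms: divinylzinc, C=C[Zn]C=C
Why: Amino-alcohol-catalysed enantioselective alkenylzinc addition (Oppolzer type); (−)-MIB directs transfer to the Si face of the aldehyde, which should set C8 as R under reagent control, the remote C10 centre having little say.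

Step 5
Reactants: 7 allylic alcohol
Product: 8 (3R,5R)-5,9-dimethyl-3-(triethylsilyloxy)-5-(trimethylsilyloxy)deca-1,8-diene
Conditions: TESCl, imidazole, CH2Cl2, 0 °C
Reagents that add atoms: chlorotriethylsilane, CC[Si](Cl)(CC)CC
Why: Routine silylation of the secondary alcohol; O8 stays masked as the TES ether up to step 18.

Step 6
Reactants: 8 diene
Product: 10 (4R,6R)-4-methyl-6-(triethylsilyloxy)-4-(trimethylsilyloxy)oct-7-enal, via ozonide 9 (not isolated)
Conditions: O3 (1 equiv, Sudan Red end point), CH2Cl2, −78 °C; then PPh3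
Reagents that add atoms: ozone, [O-][O+]=O
Why: Ozonolysis with reductive work-up; ozone should select the electron-rich trisubstituted alkene over the monosubstituted vinyl group that carries an allylic silyloxy group.

Step 7
Reactants: 11 (R)-4-benzyloxazolidin-2-one; 12 (E)-but-2-enoyl chloride
Product: 14 (R)-4-benzyl-3-[(E)-but-2-enoyl]oxazolidin-2-one, via N-lithio oxazolidinone 13 (not isolated)
Conditions: n-BuLi, THF, −78 °C; then 12, −78 → 0 °C
Reagents that add atoms: none
Why: N-acylation of the lithiated Evans auxiliary.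

Step 8
Reactants: 14 crotonyl imide; 10 aldehyde
Product: 17 (R)-4-benzyl-3-[(2R,3S,6R,8R)-2-ethenyl-3-hydroxy-6-methyl-8-(triethylsilyloxy)-6-(trimethylsilyloxy)dec-9-enoyl]oxazolidin-2-one, via boron dienolate 15 (not isolated), via boron aldolate 16 (not isolated)
Conditions: Bu2BOTf, Et3N, CH2Cl2, −78 → 0 °C; then 10, −78 → 0 °C; pH 7 buffer, MeOH, H2O2, 0 °C
Reagents that add atoms: none
Why: Evans syn-aldol of the crotonate imide; the Z(O)-boron dienolate formed by γ-deprotonation reacts at its α-carbon through a chair Zimmerman–Traxler transition state, and the (R)-auxiliary sets C3 and C4 (C3–O and C4–C15 anti along the chain, which becomes cis on ring A).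

Step 9
Reactants: 17 aldol adduct
Product: 18 (R)-4-benzyl-3-[(2S,3S,6R,8R)-3-hydroxy-6-methyl-2-[(S)-oxiran-2-yl]-8-(triethylsilyloxy)-6-(trimethylsilyloxy)dec-9-enoyl]oxazolidin-2-one
Conditions: VO(acac)2 (10 mol%), t-BuOOH (decane), CH2Cl2, 0 → 23 °C
Reagents that add atoms: tert-butyl hydroperoxide, CC(C)(C)OO
Why: Hydroxyl-directed vanadium epoxidation of the homoallylic alkene through a chair vanadate transition state with the C2 chain and the C4 acyl group equatorial, which should put the oxirane oxygen 1,3-syn to O3 and anti to C15; the other vinyl group has no free hydroxyl within reach.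

Step 10
Reactants: 18 epoxy imide
Product: 20 (2S,3S,6R,8R)-6-methyl-2-[(S)-oxiran-2-yl]-8-(triethylsilyloxy)dec-9-ene-1,3,6-triol, via trimethylsilyl ether diol 19 (not isolated)
Conditions: LiBH4, MeOH (2 equiv), THF, 0 °C; then K2CO3, MeOH, 23 °C
Reagents that add atoms: none
Why: Reductive removal of the auxiliary (the imide is reduced faster than the epoxide), then methanolysis of the tertiary TMS ether, which the secondary TES ether should survive.

Step 11
Reactants: 20 epoxy triol
Product: 21 epoxy alcohol with free tertiary O10-H and TBS ethers at O3 and O15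
Conditions: TBSOTf (2.3 equiv), 2,6-lutidine, CH2Cl2, −78 °C
Reagents that add atoms: tert-butyldimethylsilyl trifluoromethanesulfonate, CC(C)(C)[Si](C)(C)OS(=O)(=O)C(F)(F)F
Why: Silyl triflate silylation of the primary and the hindered secondary hydroxyl; the tertiary hydroxyl is too slow at −78 °C.

Step 12
Reactants: 21 epoxy alcohol
Product: 22 [(2R,3R,4S,7R)-4-(tert-butyldimethylsilyloxy)-3-(tert-butyldimethylsilyloxymethyl)-7-methyl-7-[(2R)-2-(triethylsilyloxy)but-3-enyl]oxepan-2-yl]methanol (ring A; O3, C15, C6 and the C10 methyl on one face)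
Conditions: CSA (10 mol%), CH2Cl2 (0.01 M), 0 → 23 °C
Reagents that add atoms: none
Why: Acid-catalysed intramolecular epoxide opening by the tertiary hydroxyl, 7-exo-tet at the internal carbon (favoured over 8-endo by ring size and by charge build-up at the more substituted carbon) with inversion at C5, which places C6 cis to C15 and O3 and trans to the C9 arm; the silyl ethers cannot act as neighbouring groups.

Step 13
Reactants: 22 oxepane alcohol
Product: 24 oxepane A carrying CH2OH at C5 and the arm CH2–CH(OTES)–CHO at C10, via ozonide 23 (not isolated)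
Conditions: O3, CH2Cl2, −78 °C; then PPh3
Reagents that add atoms: ozone, [O-][O+]=O
Why: Ozonolysis of the only alkene with reductive work-up gives the α-silyloxy aldehyde (C7).

Step 14
Reactants: 24 hydroxy aldehyde; 25 methyl acrylate
Product: 26 Baylis–Hillman adduct (C7 carbinol as an epimer mixture; C6 alcohol free)
Conditions: DABCO (1 equiv), methyl acrylate (neat), 23 °C
Reagents that add atoms: none
Why: Morita–Baylis–Hillman reaction; α-silyloxy aldehydes are activated electrophiles, the new C7 centre is erased in step 16, and the weak amine base should not epimerise C8.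

Step 15
Reactants: 26 diol
Product: 27 C6 aldehyde with the Baylis–Hillman alcohol intact
Conditions: TEMPO (10 mol%), PhI(OAc)2, CH2Cl2, 23 °C
Reagents that add atoms: none
Why: Oxoammonium oxidation selects the primary alcohol and leaves the electron-poor, hindered secondary allylic alcohol.

Step 16
Reactants: 27 hydroxy aldehyde
Product: 29 ring-A aldehyde with the (Z)-2-(bromomethyl)enoate arm (key-step precursor), via alkoxysulfonium bromide 28 (not isolated)
Conditions: NBS, Me2S, CH2Cl2, −20 → 0 °C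
Reagents that add atoms: N-bromosuccinimide, O=C1CCC(=O)N1Br
Why: Corey–Kim-type activation of the Baylis–Hillman alcohol and SN2′ attack of bromide give the thermodynamically preferred (Z)-2-(bromomethyl)enoate under neutral conditions that the aldehyde and silyl ethers tolerate.

Step 17
Reactants: 29 aldehyde–allyl bromide
Product: 32 silyl-protected tricyclic α-methylene lactone, via allylchromium(III) species 30 (not isolated), via chromium alkoxide 31 (not isolated)
Conditions: CrCl2 (8 equiv), THF, 3 mM, slow addition of 29, 25 °C; aq NH4Cl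
Reagents that add atoms: none
Why: Two equivalents of Cr(II) reduce the allylic C–Br bond to allylchromium(III) species 30, whose E and Z forms interconvert so that the bromide geometry is immaterial; it adds through its γ-carbon C7 to the C6 aldehyde in a chair transition state with allylic transposition, which forms C6–C7 and leaves the C11=C13 methylene, and chromium alkoxide 31 then acylates on C12 with loss of methanol. The closest known reaction is the intramolecular Nozaki–Hiyama–Kishi (Barbier) cyclisation of 2-(alkoxycarbonyl)allyl halides onto aldehydes, which gives ring-fused α-methylene-γ-butyrolactones, medium rings included. Oxepane B closes by carbonyl addition in a 7-exo-trig mode and the lactone by 5-exo-trig acyl substitution. C6 and C7 are set together: the chair with the aldehyde substituent (C5) equatorial gives the anti adduct and hence the trans-fused lactone, and the facial sense is set by the C8 centre, whose silyloxy group should take the pseudo-equatorial site of the forming ring (C11 cis to O8), and by C5, which is tied into oxepane A. The step needs this one diastereomer in a ring that bridges the two faces of oxepane A; the substrate secures it by having the C5 and C10 arms already trans on ring A, so that the bond made is remote from both bridgeheads, while high dilution suppresses intermolecular coupling and the poor leaving ability of the silyloxy group guards against β-elimination from the C7-bound chromium form.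

Step 18
Reactants: 32 tricycle
Product: 33 diol (O8-H and O15-H free; O3 TBS)
Conditions: HF·pyridine, pyridine, THF, 0 → 23 °C
Reagents that add atoms: none
Why: Buffered fluoride desilylation should cleave the triethylsilyl ether and the primary TBS ether well before the hindered secondary TBS ether at C3.

Step 19
Reactants: 33 diol
Product: 34 C15 monoacetate
Conditions: AcCl (1.1 equiv), 2,4,6-collidine, CH2Cl2, −78 °C
Reagents that add atoms: acetyl chloride, CC(Cl)=O
Why: Low-temperature acylation with acetyl chloride and collidine selects the primary hydroxyl over the hindered secondary C8 hydroxyl.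

Step 20
Reactants: 35 3-methylfuran-2(5H)-one
Product: 36 sodium (Z)-4-hydroxy-2-methylbut-2-enoate
Conditions: NaOH (1.0 equiv), H2O, 23 °C; lyophilise
Reagents that add atoms: sodium hydroxide, [Na+].[OH-]
Why: Saponification opens the butenolide, whose ring fixes the Z geometry; the salt cannot relactonise.

Step 21
Reactants: 36 sodium salt
Product: 37 (Z)-4-acetoxy-2-methylbut-2-enoic acid
Conditions: Ac2O (1.5 equiv), DMAP (cat.), pyridine, 0 °C; cold dilute HCl to pH 3
Reagents that add atoms: acetic anhydride, CC(=O)OC(C)=O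
Why: DMAP-catalysed O-acetylation of the primary allylic alcohol should outrun activation of the sparingly soluble carboxylate, and once acetylated the acid cannot relactonise; any material that does relactonise is recovered as 35.

Step 22
Reactants: 37 side-chain acid; 34 C8 alcohol
Product: 39 O3-TBS ether of the target, via mixed anhydride 38 (not isolated)
Conditions: 2,4,6-trichlorobenzoyl chloride, Et3N, toluene, 23 °C; then 34, toluene, 75 °C (no DMAP)
Reagents that add atoms: none
Why: Yamaguchi esterification; the DMAP-free thermal variant is used because it is the protocol that avoids Z to E isomerisation of angelate-type acids.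

Step 23
Reactants: 39 silyl ether
Product: 40 CNP0148432.1 (target)
Conditions: HF (48% aq), MeCN, 0 → 23 °C
Reagents that add atoms: none
Why: Acidic fluoride desilylation of the secondary TBS ether; the acetates, the unsaturated ester and the α-methylene lactone are not affected.

**Compound list**

1 | (R)-linalool | C=C[C@](C)(O)CCC=C(C)C | starting material
2 | B-alkyl-9-BBN adduct of 1 (boron on the former terminal vinyl carbon) | C1CC2CCCC(C1)B2CC[C@](C)(O)CCC=C(C)C | intermediate
3 | (R)-3,7-dimethyloct-6-ene-1,3-diol | OCC[C@](C)(O)CCC=C(C)C | intermediate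
4 | (R)-3,7-dimethyl-1,3-bis(trimethylsilyloxy)oct-6-ene | C[Si](C)(C)OCC[C@](C)(O[Si](C)(C)C)CCC=C(C)C | intermediate
5 | alkoxydimethylsulfonium chloride at the primary oxygen of 4 | C[S+](C)OCC[C@](C)(O[Si](C)(C)C)CCC=C(C)C.[Cl-] | intermediate
6 | (R)-3,7-dimethyl-3-(trimethylsilyloxy)oct-6-enal | O=CC[C@](C)(O[Si](C)(C)C)CCC=C(C)C | intermediate
7 | (3R,5R)-5,9-dimethyl-5-(trimethylsilyloxy)deca-1,8-dien-3-ol | C=C[C@H](O)C[C@](C)(O[Si](C)(C)C)CCC=C(C)C | intermediate
8 | (3R,5R)-5,9-dimethyl-3-(triethylsilyloxy)-5-(trimethylsilyloxy)deca-1,8-diene | C=C[C@H](O[Si](CC)(CC)CC)C[C@](C)(O[Si](C)(C)C)CCC=C(C)C | intermediate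
9 | ozonide (1,2,4-trioxolane) of the trisubstituted alkene of 8 | C=C[C@H](O[Si](CC)(CC)CC)C[C@](C)(O[Si](C)(C)C)CCC1OOC(C)(C)O1 | intermediate
10 | (4R,6R)-4-methyl-6-(triethylsilyloxy)-4-(trimethylsilyloxy)oct-7-enal | C=C[C@H](O[Si](CC)(CC)CC)C[C@](C)(O[Si](C)(C)C)CCC=O | intermediate
11 | (R)-4-benzyloxazolidin-2-one | O=C1N[C@H](Cc2ccccc2)CO1 | starting material
12 | (E)-but-2-enoyl chloride | C/C=C/C(Cl)=O | starting material
13 | N-lithio-(R)-4-benzyloxazolidin-2-one | [Li]N1[C@H](Cc2ccccc2)COC1=O | intermediate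
14 | (R)-4-benzyl-3-[(E)-but-2-enoyl]oxazolidin-2-one | C/C=C/C(=O)N1[C@H](Cc2ccccc2)COC1=O | intermediate
15 | (Z)-dibutylboron dienolate of 14 | C=C/C=C(\OB(CCCC)CCCC)N1[C@H](Cc2ccccc2)COC1=O | intermediate
16 | dibutylboron aldolate of 17 | C=C[C@H](O[Si](CC)(CC)CC)C[C@](C)(O[Si](C)(C)C)CC[C@H](OB(CCCC)CCCC)[C@@H](C=C)C(=O)N1[C@H](Cc2ccccc2)COC1=O | intermediate
17 | Evans syn-aldol adduct, (2R,3S,6R,8R)-2-ethenyl-3-hydroxy acyl imide | C=C[C@H](O[Si](CC)(CC)CC)C[C@](C)(O[Si](C)(C)C)CC[C@H](O)[C@@H](C=C)C(=O)N1[C@H](Cc2ccccc2)COC1=O | intermediate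
18 | epoxy imide, (2S,3S,6R,8R) with (S)-oxiran-2-yl at C2 of the acyl chain | C=C[C@H](O[Si](CC)(CC)CC)C[C@](C)(O[Si](C)(C)C)CC[C@H](O)[C@@H]([C@H]1CO1)C(=O)N1[C@H](Cc2ccccc2)COC1=O | intermediate
19 | epoxy 1,3-diol still carrying the tertiary TMS ether | C=C[C@H](O[Si](CC)(CC)CC)C[C@](C)(O[Si](C)(C)C)CC[C@H](O)[C@H](CO)[C@H]1CO1 | intermediate
20 | (2S,3S,6R,8R)-6-methyl-2-[(S)-oxiran-2-yl]-8-(triethylsilyloxy)dec-9-ene-1,3,6-triol | C=C[C@H](O[Si](CC)(CC)CC)C[C@](C)(O)CC[C@H](O)[C@H](CO)[C@H]1CO1 | intermediate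
21 | 1,3-bis-TBS ether of 20 (tertiary hydroxyl free) | C=C[C@H](O[Si](CC)(CC)CC)C[C@](C)(O)CC[C@H](O[Si](C)(C)C(C)(C)C)[C@H](CO[Si](C)(C)C(C)(C)C)[C@H]1CO1 | intermediate
22 | oxepane A alcohol, [(2R,3R,4S,7R)-4-TBSO-3-(TBSOCH2)-7-methyl-7-[(2R)-2-(triethylsilyloxy)but-3-enyl]oxepan-2-yl]methanol | OC[C@@H]1O[C@](C)(CC[C@H](O[Si](C)(C)C(C)(C)C)[C@@H]1CO[Si](C)(C)C(C)(C)C)C[C@@H](O[Si](CC)(CC)CC)C=C | intermediate
23 | ozonide of the vinyl group of 22 | OC[C@@H]1O[C@](C)(CC[C@H](O[Si](C)(C)C(C)(C)C)[C@@H]1CO[Si](C)(C)C(C)(C)C)C[C@@H](O[Si](CC)(CC)CC)C1OOCO1 | intermediate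
24 | oxepane A with CH2OH at C5 and the (R)-2-(triethylsilyloxy)-3-oxopropyl arm at C10 | OC[C@@H]1O[C@](C)(CC[C@H](O[Si](C)(C)C(C)(C)C)[C@@H]1CO[Si](C)(C)C(C)(C)C)C[C@@H](O[Si](CC)(CC)CC)C=O | intermediate
25 | methyl acrylate | C=CC(=O)OC | starting material
26 | Baylis–Hillman adduct of 24 (C7 epimers) | OC[C@@H]1O[C@](C)(CC[C@H](O[Si](C)(C)C(C)(C)C)[C@@H]1CO[Si](C)(C)C(C)(C)C)C[C@@H](O[Si](CC)(CC)CC)C(O)C(=C)C(=O)OC | intermediate
27 | C6 aldehyde of 26 | O=C[C@@H]1O[C@](C)(CC[C@H](O[Si](C)(C)C(C)(C)C)[C@@H]1CO[Si](C)(C)C(C)(C)C)C[C@@H](O[Si](CC)(CC)CC)C(O)C(=C)C(=O)OC | intermediate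
28 | alkoxydimethylsulfonium bromide at O7 of 27 | O=C[C@@H]1O[C@](C)(CC[C@H](O[Si](C)(C)C(C)(C)C)[C@@H]1CO[Si](C)(C)C(C)(C)C)C[C@@H](O[Si](CC)(CC)CC)C(O[S+](C)C)C(=C)C(=O)OC.[Br-] | intermediate
29 | ring-A aldehyde with the (8R)-triethylsilyloxy (Z)-2-(bromomethyl)enoate arm (key-step precursor; C15 as TBS ether) | O=C[C@@H]1O[C@](C)(CC[C@H](O[Si](C)(C)C(C)(C)C)[C@@H]1CO[Si](C)(C)C(C)(C)C)C[C@@H](O[Si](CC)(CC)CC)/C=C(\CBr)C(=O)OC | intermediate
30 | allylchromium(III) dichloride from 29 (E/Z interconverting) | O=C[C@@H]1O[C@](C)(CC[C@H](O[Si](C)(C)C(C)(C)C)[C@@H]1CO[Si](C)(C)C(C)(C)C)C[C@@H](O[Si](CC)(CC)CC)C=C(C[Cr](Cl)Cl)C(=O)OC | intermediate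
31 | chromium(III) alkoxide of the bicyclic hydroxy ester (C6–C7 formed) | COC(=O)C(=C)[C@H]1[C@H](O[Cr](Cl)Cl)[C@@H]2O[C@](C)(CC[C@H](O[Si](C)(C)C(C)(C)C)[C@@H]2CO[Si](C)(C)C(C)(C)C)C[C@H]1O[Si](CC)(CC)CC | intermediate
32 | tricyclic α-methylene lactone, O3 and O15 as TBS ethers, O8 as TES ether (key-step product) | C=C1C(=O)O[C@@H]2[C@@H]3O[C@](C)(CC[C@H](O[Si](C)(C)C(C)(C)C)[C@@H]3CO[Si](C)(C)C(C)(C)C)C[C@@H](O[Si](CC)(CC)CC)[C@@H]12 | intermediate
33 | tricyclic 8,15-diol, O3 TBS | C=C1C(=O)O[C@@H]2[C@@H]3O[C@](C)(CC[C@H](O[Si](C)(C)C(C)(C)C)[C@@H]3CO)C[C@@H](O)[C@@H]12 | intermediate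
34 | tricyclic 15-acetate 8-alcohol, O3 TBS | C=C1C(=O)O[C@@H]2[C@@H]3O[C@](C)(CC[C@H](O[Si](C)(C)C(C)(C)C)[C@@H]3COC(C)=O)C[C@@H](O)[C@@H]12 | intermediate
35 | 3-methylfuran-2(5H)-one | CC1=CCOC1=O | starting material
36 | sodium (Z)-4-hydroxy-2-methylbut-2-enoate | [Na+].[O-]C(=O)/C(C)=C\CO | intermediate
37 | (Z)-4-acetoxy-2-methylbut-2-enoic acid | OC(=O)/C(C)=C\COC(C)=O | intermediate
38 | mixed anhydride of 37 with 2,4,6-trichlorobenzoic acid | O=C(OC(=O)/C(C)=C\COC(C)=O)c1c(Cl)cc(Cl)cc1Cl | intermediate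
39 | O3-TBS ether of the target | C=C1C(=O)O[C@@H]2[C@@H]3O[C@](C)(CC[C@H](O[Si](C)(C)C(C)(C)C)[C@@H]3COC(C)=O)C[C@@H](OC(=O)/C(C)=C\COC(C)=O)[C@@H]12 | intermediate
40 | CNP0148432.1, (3S,4S,5R,6S,7R,8R,10R) | C=C1C(=O)O[C@@H]2[C@@H]3O[C@](C)(CC[C@H](O)[C@@H]3COC(C)=O)C[C@@H](OC(=O)/C(C)=C\COC(C)=O)[C@@H]12 | target

**Step count and risks**

Total step count: 23. Longest linear sequence: 20 (steps 1–6, 8–19, 22, 23).

Steps most likely to fail:

1. Step 17. Intermolecular allylation or simple reduction of the allylchromium may outrun closure of the strained, trans-bridged seven-membered ring, or the ring may close with the wrong facial sense at C6/C7. The fallback closes the same bond by a single-electron ketyl–olefin cyclisation and adds the methylene afterwards. It sets out from 24: Wittig reaction with methyl 2-(triphenylphosphoranylidene)propanoate should give the (E)-2-methyl enoate alcohol F1; TEMPO/PhI(OAc)2 oxidises it to the C6 aldehyde F2; SmI2 in THF/t-BuOH at −78 °C should add the C6 ketyl to C7 (7-exo-trig), and after protonation of the samarium enolate the alkoxide lactonises to the α-methyl lactone F3. Deprotonation (LiHMDS, −78 °C) and PhSeBr give the α-phenylseleno lactone F4, H2O2 gives the selenoxide F5, and its syn-elimination into the methyl group, the usual course for trans-fused lactones, comes back to the route at 32.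

2. Step 12. The tertiary hydroxyl may attack too slowly, so that acid-induced silyl loss or opening at the terminal carbon (8-endo) competes. The fallback enforces the regiochemistry with a Sharpless 2,3-epoxy alcohol and sets C5 by reagent control. It sets out from 10: TEMPO oxidation of commercial 3-[(4-methoxybenzyl)oxy]propan-1-ol gives 3-[(4-methoxybenzyl)oxy]propanal F6; deconjugative Knoevenagel condensation with malonic acid (Et3N, heat) gives (E)-5-[(4-methoxybenzyl)oxy]pent-3-enoic acid F7; acylation of 11 (PivCl, Et3N, LiCl) gives the imide F8. Its boron enolate (Bu2BOTf, i-Pr2NEt) and 10 should give the syn-aldol adduct F9 with an (E)-3-(PMB-oxy)propenyl group at C4. LiBH4 gives the TMS-protected diol F10 and K2CO3/MeOH in the same flask the triol F11; TBSOTf gives the bis-TBS ether F12; DDQ gives the (E)-allylic alcohol F13. Sharpless epoxidation with L-(+)-diethyl tartrate should give the (5S,6S)-epoxy alcohol F14, in which the hydroxymethyl group deactivates C6. Ti(Oi-Pr)4 in toluene (or CSA) then closes the oxepane at C5 to the diol F15; NaIO4 cleaves it to the aldehyde F16 and NaBH4 in the same flask reduces this, which comes back to the route at 22.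

3. Step 9. Directed epoxidation of a terminal homoallylic alkene may be slow and show poor facial selectivity. The fallback sets C5 by iodocarbonate cyclisation through an all-equatorial six-membered ring. It sets out from 17: LiBH4 gives the 1,3-diol F17 (TMS ether kept); TBSCl/imidazole silylates the primary hydroxyl to F18; Boc2O/DMAP gives the tert-butyl carbonate F19; IBr in toluene at −85 °C should give the cyclic iodocarbonate F20 with the C2 chain, CH2OTBS and CH2I all equatorial. K2CO3/MeOH then opens the carbonate, closes the epoxide and removes the TMS group to give the epoxy diol F21; TBSOTf (1.1 equiv) at −78 °C silylates O3, which comes back to the route at 21.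

Further compounds
F1 | step 17 | (E)-2-methyl enoate arm, C6 alcohol | OC[C@@H]1O[C@](C)(CC[C@H](O[Si](C)(C)C(C)(C)C)[C@@H]1CO[Si](C)(C)C(C)(C)C)C[C@@H](O[Si](CC)(CC)CC)/C=C(\C)C(=O)OC
F2 | step 17 | (E)-2-methyl enoate arm, C6 aldehyde | O=C[C@@H]1O[C@](C)(CC[C@H](O[Si](C)(C)C(C)(C)C)[C@@H]1CO[Si](C)(C)C(C)(C)C)C[C@@H](O[Si](CC)(CC)CC)/C=C(\C)C(=O)OC
F3 | step 17 | tricyclic α-methyl lactone (C11 epimers) | CC1C(=O)O[C@@H]2[C@@H]3O[C@](C)(CC[C@H](O[Si](C)(C)C(C)(C)C)[C@@H]3CO[Si](C)(C)C(C)(C)C)C[C@@H](O[Si](CC)(CC)CC)[C@@H]12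
F4 | step 17 | α-methyl-α-phenylseleno lactone | CC1([Se]c4ccccc4)C(=O)O[C@@H]2[C@@H]3O[C@](C)(CC[C@H](O[Si](C)(C)C(C)(C)C)[C@@H]3CO[Si](C)(C)C(C)(C)C)C[C@@H](O[Si](CC)(CC)CC)[C@@H]12
F5 | step 17 | selenoxide of F4 | CC1([Se](=O)c4ccccc4)C(=O)O[C@@H]2[C@@H]3O[C@](C)(CC[C@H](O[Si](C)(C)C(C)(C)C)[C@@H]3CO[Si](C)(C)C(C)(C)C)C[C@@H](O[Si](CC)(CC)CC)[C@@H]12
F6 | step 12 | 3-[(4-methoxybenzyl)oxy]propanal | COc1ccc(COCCC=O)cc1
F7 | step 12 | (E)-5-[(4-methoxybenzyl)oxy]pent-3-enoic acid | COc1ccc(COC/C=C/CC(=O)O)cc1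
F8 | step 12 | (R)-4-benzyl-3-[(E)-5-[(4-methoxybenzyl)oxy]pent-3-enoyl]oxazolidin-2-one | COc1ccc(COC/C=C/CC(=O)N2[C@H](Cc3ccccc3)COC2=O)cc1
F9 | step 12 | syn-aldol adduct with (E)-3-(PMB-oxy)propenyl at C4 | C=C[C@H](O[Si](CC)(CC)CC)C[C@](C)(O[Si](C)(C)C)CC[C@H](O)[C@@H](/C=C/COCc1ccc(OC)cc1)C(=O)N1[C@H](Cc2ccccc2)COC1=O
F10 | step 12 | 1,3-diol with tertiary TMS ether | C=C[C@H](O[Si](CC)(CC)CC)C[C@](C)(O[Si](C)(C)C)CC[C@H](O)[C@H](CO)/C=C/COCc1ccc(OC)cc1
F11 | step 12 | triol with allylic PMB ether | C=C[C@H](O[Si](CC)(CC)CC)C[C@](C)(O)CC[C@H](O)[C@H](CO)/C=C/COCc1ccc(OC)cc1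
F12 | step 12 | bis-TBS ether of F11 | C=C[C@H](O[Si](CC)(CC)CC)C[C@](C)(O)CC[C@H](O[Si](C)(C)C(C)(C)C)[C@H](CO[Si](C)(C)C(C)(C)C)/C=C/COCc1ccc(OC)cc1
F13 | step 12 | (E)-allylic alcohol | C=C[C@H](O[Si](CC)(CC)CC)C[C@](C)(O)CC[C@H](O[Si](C)(C)C(C)(C)C)[C@H](CO[Si](C)(C)C(C)(C)C)/C=C/CO
F14 | step 12 | (5S,6S)-2,3-epoxy alcohol | C=C[C@H](O[Si](CC)(CC)CC)C[C@](C)(O)CC[C@H](O[Si](C)(C)C(C)(C)C)[C@H](CO[Si](C)(C)C(C)(C)C)[C@@H]1O[C@H]1CO
F15 | step 12 | oxepane A with a 1,2-dihydroxyethyl group at C5 | OC[C@H](O)[C@@H]1O[C@](C)(CC[C@H](O[Si](C)(C)C(C)(C)C)[C@@H]1CO[Si](C)(C)C(C)(C)C)C[C@@H](O[Si](CC)(CC)CC)C=C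
F16 | step 12 | oxepane A C6 aldehyde with the vinyl arm | O=C[C@@H]1O[C@](C)(CC[C@H](O[Si](C)(C)C(C)(C)C)[C@@H]1CO[Si](C)(C)C(C)(C)C)C[C@@H](O[Si](CC)(CC)CC)C=C
F17 | step 9 | 2-ethenyl-1,3-diol from 17 (TMS ether kept) | C=C[C@H](O[Si](CC)(CC)CC)C[C@](C)(O[Si](C)(C)C)CC[C@H](O)[C@H](CO)C=C
F18 | step 9 | primary TBS ether of F17 | C=C[C@H](O[Si](CC)(CC)CC)C[C@](C)(O[Si](C)(C)C)CC[C@H](O)[C@H](CO[Si](C)(C)C(C)(C)C)C=C
F19 | step 9 | O3 tert-butyl carbonate | C=C[C@H](O[Si](CC)(CC)CC)C[C@](C)(O[Si](C)(C)C)CC[C@H](OC(=O)OC(C)(C)C)[C@H](CO[Si](C)(C)C(C)(C)C)C=C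
F20 | step 9 | cyclic iodocarbonate (all-equatorial 1,3-dioxan-2-one) | C=C[C@H](O[Si](CC)(CC)CC)C[C@](C)(O[Si](C)(C)C)CC[C@@H]1OC(=O)O[C@H](CI)[C@H]1CO[Si](C)(C)C(C)(C)C
F21 | step 9 | epoxy diol with O15 TBS | C=C[C@H](O[Si](CC)(CC)CC)C[C@](C)(O)CC[C@H](O)[C@H](CO[Si](C)(C)C(C)(C)C)[C@H]1CO1
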